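**Assumption:** "Mutafran C" is taken to be mutafuran C, and the SMILES is authoritative. It describes a trans-2,5-disubstituted THF with C2 (ester chain) R, C5 (alkynyl) S, and both alkenes E.

## Retrosynthetic overview
1. The only ring, the THF, is not built. It is the ring of lactone 1 ((S)-5-(hydroxymethyl)butyrolactone, from the L-glutamic acid/levoglucosenone pool). Its stereocentre becomes C2 of the target.
2. Disconnection A (side-chain CH2–CH2): 1 + methyl acrylate 2 ⇒ lactone ester 3, by a photoredox deoxygenative Giese addition.
3. Disconnection B (C5–C(sp), sets C5): lactol 4 (from 3) + alkynyl sulfone 5 ⇒ trans-alkynyl THF 6, by a new photoredox deoxygenative anomeric-radical alkynylation.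
4. Disconnection C (C(sp)–C(sp2)): 6 + symmetric (E,E)-dibromide 8 (one step from diyne 7) ⇒ mutafuran C 9, by mono-Sonogashira coupling.

## Route

**Step 1**
- Reactants: 1, (S)-5-(hydroxymethyl)dihydrofuran-2(3H)-one; 2, methyl acrylate
- Product: 3, methyl 4-[(2R)-5-oxotetrahydrofuran-2-yl]butanoate
- Conditions: 5,7-di-tert-butyl-3-phenylbenzoxazolium BF4 (1.2 equiv), pyridine (1.2 equiv), MTBE, rt, 15 min, filter; then 2 (2 equiv), [Ir(ppy)2(dtbbpy)]PF6 (1 mol %), n-Bu4NOAc, MTBE/DMA, 450 nm LEDs, rt
- Reagents that add atoms: methyl acrylate, C=CC(=O)OC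
- Why: In this photoredox deoxygenative Giese addition, the benzoxazolium adduct of the primary alcohol is oxidised and β-scission gives RCH2•, which adds to acrylate before the α-ester radical is reduced and protonated; the radical sits next to the purchased stereocentre rather than on it, so the geometry is kept (S→R is only a CIP rank change) and the lactone is inert.

**Step 2**
- Reactants: 3, methyl 4-[(2R)-5-oxotetrahydrofuran-2-yl]butanoate
- Product: 4, methyl 4-[(2R,5RS)-5-hydroxytetrahydrofuran-2-yl]butanoate (lactol, anomer mixture)
- Conditions: Sia2BH (2.5 equiv, from BH3·THF and 2-methyl-2-butene), THF, 0 °C → rt; then H2O2, pH 7 buffer, 0 °C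
- Reagents that add atoms: none
- Why: Disiamylborane reduces γ-lactones chemoselectively to the lactol stage and leaves acyclic methyl esters untouched; C2 is remote from the carbonyl and cannot epimerise, and the anomeric mixture does not matter because that centre becomes a radical in step 3.

**Step 3 (key step)**
- Reactants: 4, lactol; 5, p-tolyl 2-(trimethylsilyl)ethynyl sulfone
- Product: 6, methyl 4-[(2R,5S)-5-[(trimethylsilyl)ethynyl]tetrahydrofuran-2-yl]butanoate (trans; the minor cis isomer is removed on silica)
- Conditions: 5,7-di-tert-butyl-3-phenylbenzoxazolium BF4 (1.2 equiv), pyridine (1.2 equiv), MTBE, 0 °C, 20 min, filter; then 5 (1.5 equiv), [Ir(ppy)2(dtbbpy)]PF6 (2 mol %), 2,4,6-collidine, MTBE/MeCN, 450 nm LEDs, −20 °C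
- Reagents that add atoms: p-tolyl 2-(trimethylsilyl)ethynyl sulfone, Cc1ccc(cc1)S(=O)(=O)C#C[Si](C)(C)C
- Why: Proposed new method: the hemiacetal OH condenses with the benzoxazolium salt, and *Ir(III) oxidises the N-aryl adduct, which is deprotonated to an α-amino radical; β-scission of the exocyclic O–C5 bond (driven by carbamate C=O formation and oxygen stabilisation of the radical) then places the 5-alkyl-THF-2-yl radical only at C5, with no C2–H abstraction and so no racemisation; this nucleophilic, rapidly inverting σ-radical adds to the sulfonyl-bearing sp carbon of 5 on the face anti to the C2 side chain, because the crowded transition state next to the Ts group penalises cis approach across the ring oxygen, and at −20 °C the expected trans:cis ratio is about 4–6:1; β-elimination of Ts• follows and Ir(II) reduces Ts• to sulfinate, closing a redox-neutral cycle; the closest known reaction types are benzoxazolium-mediated deoxygenative radical couplings of ordinary alcohols and SOMOphilic alkynylation of α-oxy radicals (from C–H abstraction or α-oxy acids) with alkynyl sulfones, and their combination on a lactol is untested.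

**Step 4**
- Reactants: 7, deca-1,9-diyne
- Product: 8, (1E,9E)-1,10-dibromodeca-1,9-diene
- Conditions: Cp2Zr(H)Cl (2.4 equiv), CH2Cl2, rt, dark, 1 h; then NBS (2.4 equiv), 0 °C
- Reagents that add atoms: N-bromosuccinimide, O=C1CCC(=O)N1Br
- Why: Double hydrozirconation with Schwartz's reagent adds syn and places Zr on the terminal carbon, and bromodezirconation proceeds with retention, so both termini become (E)-vinyl bromides.

**Step 5**
- Reactants: 6, trans TMS-alkynyl THF; 8, (1E,9E)-1,10-dibromodeca-1,9-diene (3 equiv, excess recovered)
- Product: 9, mutafuran C, methyl 4-[(2R,5S)-5-[(3E,11E)-12-bromododeca-3,11-dien-1-yn-1-yl]tetrahydrofuran-2-yl]butanoate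
- Conditions: Pd(PPh3)4 (5 mol %), CuI (10 mol %), CsF (1.5 equiv), i-Pr2NH, THF/MeOH (9:1), 40 °C
- Reagents that add atoms: (1E,9E)-1,10-dibromodeca-1,9-diene, Br/C=C/CCCCCC/C=C/Br
- Why: In this in situ desilylative Sonogashira coupling, CsF/MeOH releases the terminal alkyne slowly (little Glaser dimer) and it couples with retention of the E geometry; the threefold excess of symmetric 8 favours mono-coupling and leaves the second (E)-vinyl bromide, MeOH exchange at the methyl ester is degenerate, and the base is far too weak to epimerise C5.

## Compound list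
| No. | Name | SMILES | Role |
|---|---|---|---|
| 1 | (S)-5-(hydroxymethyl)dihydrofuran-2(3H)-one | OC[C@@H]1CCC(=O)O1 | starting material |
| 2 | methyl acrylate | C=CC(=O)OC | starting material |
| 3 | methyl 4-[(2R)-5-oxotetrahydrofuran-2-yl]butanoate | COC(=O)CCC[C@@H]1CCC(=O)O1 | intermediate |
| 4 | methyl 4-[(2R,5RS)-5-hydroxytetrahydrofuran-2-yl]butanoate | COC(=O)CCC[C@@H]1CCC(O)O1 | intermediate |
| 5 | p-tolyl 2-(trimethylsilyl)ethynyl sulfone | Cc1ccc(cc1)S(=O)(=O)C#C[Si](C)(C)C | starting material |
| 6 | methyl 4-[(2R,5S)-5-[(trimethylsilyl)ethynyl]tetrahydrofuran-2-yl]butanoate | COC(=O)CCC[C@@H]1CC[C@@H](C#C[Si](C)(C)C)O1 | intermediate |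
| 7 | deca-1,9-diyne | C#CCCCCCCC#C | starting material |
| 8 | (1E,9E)-1,10-dibromodeca-1,9-diene | Br/C=C/CCCCCC/C=C/Br | intermediate |
| 9 | mutafuran C | COC(=O)CCC[C@@H]1CC[C@@H](C#C/C=C/CCCCCC/C=C/Br)O1 | target |

## Summary
- Total steps: 5
- Longest linear sequence: 4 (1 → 3 → 4 → 6 → 9)

**Steps most likely to fail**
1. **Step 3 (proposed new step).**
   - Risks: the benzoxazolium salt may be captured by the open-chain hydroxy-aldehyde tautomer, the adduct may ionise, or the trans:cis ratio may be modest.
   - Fallback (known chemistry): acetylate lactol 4 (Ac2O, pyridine), then carry out a polar oxocarbenium alkynylation with tributyl[(trimethylsilyl)ethynyl]stannane and BF3·OEt2 in CH2Cl2 at −78 °C. This is trans-favoured nucleophilic attack and also gives 6, with chromatographic removal of the cis isomer.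
2. **Step 5.**
   - Risks: statistical bis-coupling, or sluggish vinyl bromide coupling while desilylation is running.
   - Fallback: drop the symmetric dihalide. Make (1E,9E)-1-bromo-10-iododeca-1,9-diene from 7 by two successive mono-hydrozirconations (NBS, then I2). Desilylate 6 separately (K2CO3, MeOH) and couple the isolated terminal alkyne chemoselectively at the C–I bond (Pd/Cu, rt).
3. **Step 1.**
   - Risks: low efficiency for a primary, β-acyloxy alcohol, or acrylate oligomerisation.
   - Fallback: convert 1 to (S)-5-(iodomethyl)dihydrofuran-2(3H)-one (I2, PPh3, imidazole). Then run a classical halogen-abstraction chain Giese addition to 2 ((TMS)3SiH or Bu3SnH, AIBN, slow addition) to reach 3.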